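The numbers of this flask are made up.

To choose between faster dissolving and higher solubility, plan on one ratio: the selectivity factor S, the rate at which free monomer enters chains by growth over the rate at which it goes to side product.

free monomer 0.050 M; initiator 90 µM; time 8.0 d

- monomer in chains and crystals together at 8.0 d, in percent of the free monomer charged
- the change that raises the amount of monomer in chains and crystals together at 8.0 d, in percent of the free monomer charged most ("none" if none brings more than 2 percentage points) (zeta / gamma / none)
- amount of monomer in chains and crystals together at 8.0 d, in percent of the free monomer charged, after gamma

- percent here means free monomer units held: one side product counts as two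
- what is said of monomer in chains includes crystals
- where a step has two of a species, its rate is k times that concentration squared, and two are used at each turn
- crystals is a solid; its amount is given per volume of the solution
- run time (flask): 8.0 d

Free monomer stands in both rates and cancels, so S is the growth frequency over 0.0089 /M/min times dissolved monomer in chains, D. A ladder of times gives both.

An initiating radical meets free monomer, with constant 2.2 × 10⁵ /M/s, within 9.09 × 10⁻⁵ s, and a growing radical pairs into dead chain within 1.59 s. Both are far quicker than crystal growth, 4.90 h, so radical supply from the initiator balances pairing at a growing radical concentration G:

G = √(initiator rate constant 1.1 × 10⁻⁴ /min × initiator / pairing constant 6 × 10⁸ /M/s) = 5.24 × 10⁻¹⁰ M, growth frequency 15000 /M/s × G = 4.72 × 10⁻⁴ /min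

Crystals respond faster than free monomer is used, whose half-life is 1.02 d, so D rides above solubility by production over the dissolution coefficient:

D = 0.90 mM + growth frequency × free monomer / 0.0034 /min = 7.84 mM at the charge

The initiator's half-life, 4.38 d, is longer than that of free monomer, so this reckoning holds G near its first value. With G's slow fall included, 1.78% of the free monomer remains at the end.

S = 6.76, the selectivity factor at the charge, rising, with G held at its first value, to 58.9 as D falls to solubility.

Since 1/S is straight in free monomer and each side product holds two units, the loss is 15.2%, so y comes to 83.0%. Zeta lifts S at the charge to 12.1 and y to 88.7%. Gamma lowers it to 6.07 and y to 80.1%. This reckoning picks zeta.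

The forecast gives y 85.4%, above this reckoning, with zeta best and 82.2% after gamma: “Doubling the dissolution coefficient roughly halves that supersaturation”.

The simulation gives y 85.7%, best zeta (4 percentage points, against −2.5 points for gamma), and 83.1% after gamma.

    free monomer + growing radical → monomer in chains + growing radical, rate k1*[growing radical]*[free monomer] (k1 = 15000 /M/s)
    2 growing radical → dead chain (k2 = 6 × 10⁸ /M/s)
    free monomer + monomer in chains → side product (k3 = 0.0089 /M/min)
    initiator → 2 initiating radical (k4 = 1.1 × 10⁻⁴ /min)
    crystals ⇌ monomer in chains, rate k5*(cs5 - [monomer in chains]) while solid is left; crystals form when [monomer in chains] > cs5 (cs5 = 0.90 mM, k5 = 0.0034 /min)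
    free monomer + initiating radical → growing radical + monomer in chains (k6 = 2.2 × 10⁵ /M/s)

In this flask, free monomer entered chains 11 times as fast as it went to side product at 0.970 d and 29 times as fast at 8.00 d, moments later than the charge, for which S was reckoned at 6.76, and 51% of the side-product turnover up to 8.00 d was already done at 0.800 d. The neighbour flask, read at 50 h with 24.4% free monomer and 4.45 × 10⁻¹⁰ M growing radical, gets from the same rule D = 2.34 mM and S = 19.2, and it holds side product at 11.1%.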